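A direct plan would acylate 2‑methylphloroglucinol A1 with butanoyl chloride to the butyrophenone A2, methylate one hydroxyl to the monomer A3 and join two molecules of A3 with formaldehyde. Its weakest steps would be:
- the mono‑O‑methylation, because the hydroxyl to be etherified is the chelated, hindered one between acyl and methyl, while the free para hydroxyl is more acidic and would react first;
- the Friedel–Crafts acylation, because the triphenol would also give O‑acyl and diacyl products under Lewis acid;
- the formaldehyde coupling, because it passes through a quinone methide that can add to any free phenol present, and it only joins two finished halves.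

The route rests on cutting, in each ring, the bonds C1–C2 and C3–C4 (C1 carries butanoyl, C3 the bridge). This reduces pseudoaspidin to dimethyl glutarate and two molecules of 4‑methoxy‑3‑methyl‑6‑propyl‑2‑pyranone, a masked triketide. In one operation each glutarate α‑carbon is acylated by the enol lactone, and the enolate thereby released closes the ring by Claisen condensation onto the glutarate ester, so both hexasubstituted rings arise from open‑chain material. The bridge CH2 is the central carbon of glutarate, the methoxy group is the enol ether oxygen of the pyranone and the butanoyl group its unmasked lactone enol; phenol methylation, Friedel–Crafts acylation and methylene coupling therefore do not occur.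

Key step: step 4

Remark: ring atoms are numbered C1 (butanoyl), C2 (OH), C3 (bridge CH2), C4 (OH), C5 (methyl), C6 (methoxy); the same locants are used for the corresponding atoms of the open‑chain precursors.

Step 1
Reactants: 1 ethyl 2‑methyl‑3‑oxobutanoate (ethyl 2‑methylacetoacetate); 2 N‑methoxy‑N‑methylbutanamide
Product: 3 ethyl 2‑methyl‑3,5‑dioxooctanoate
Conditions: NaH (1.1 equiv), THF, 0 °C; n‑BuLi (1.05 equiv), 0 °C; 2 (0.9 equiv), 0 °C → rt; aq. HCl
Reagents that add atoms: N‑methoxy‑N‑methylbutanamide (CCCC(=O)N(C)OC)
Why: Huckin–Weiler γ‑acylation of the acetoacetate dianion, in which the more basic terminal carbanion attacks the Weinreb amide and the chelated tetrahedral adduct prevents a second addition and product‑induced quenching.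

Step 2
Reactants: 3 ethyl 2‑methyl‑3,5‑dioxooctanoate
Product: 4 4‑hydroxy‑3‑methyl‑6‑propyl‑2H‑pyran‑2‑one
Conditions: DBU (1.1 equiv), toluene, 90 °C; 1 M HCl
Reagents that add atoms: none
Why: Base‑mediated lactonisation (intramolecular O‑acylation of the 5‑enol by the ester) closes the six‑membered 4‑hydroxy‑2‑pyranone, the standard cyclisation of 3,5‑dioxoalkanoates.

Step 3
Reactants: 4 4‑hydroxy‑3‑methyl‑6‑propyl‑2H‑pyran‑2‑one; 5 dimethyl sulfate
Product: 6 4‑methoxy‑3‑methyl‑6‑propyl‑2H‑pyran‑2‑one
Conditions: Me2SO4 (1.2 equiv), K2CO3 (1.5 equiv), acetone, reflux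
Reagents that add atoms: dimethyl sulfate (COS(=O)(=O)OC)
Why: O‑alkylation of the vinylogous acid with a hard electrophile should give the conjugated 2‑pyranone ether in preference to the 2‑methoxy‑4‑pyranone, with the C3 methyl disfavouring C‑alkylation; this is the only place where the future aryl methyl ether is made, and no other hydroxyl is present.

Step 4
Reactants: 6 4‑methoxy‑3‑methyl‑6‑propyl‑2H‑pyran‑2‑one (two molecules); 7 dimethyl pentanedioate (dimethyl glutarate)
Product: 10 pseudoaspidin, via mono‑acylated glutarate 8 (not isolated), via bis(β‑keto ester) 9 (not isolated)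
Conditions: 7, LiN(i‑Pr)2 (1.05 equiv), THF, −78 °C; 6 (1.0 equiv), −78 → −20 °C; LiN(i‑Pr)2 (2.1 equiv), −78 °C; 6 (1.05 equiv), −78 → 0 °C; then Mg(OMe)2 (4 equiv), MeOH, 50 °C, Ar; 1 M HCl
Reagents that add atoms: dimethyl glutarate (COC(=O)CCCC(=O)OC)
Why: Proposed new method: the lithium ester enolate of 7 should add to the lactone carbonyl of 6 (an enol ester and the hardest electrophilic site, whereas C4 is deactivated by its methoxy group and C6 by its alkyl group and ring oxygen), and collapse of the adduct opens the ring to the β‑keto ester 8 (new bond C3–C4) while releasing exactly the vinylogous 1,3‑diketone enolate at C1 that is needed next; after renewed deprotonation the second α‑carbon is acylated in the same way to 9, and each C1 enolate then attacks the neighbouring glutarate ester carbon (new bond C1–C2) with loss of methanol and enolisation to the aromatic ring. The closest known reaction types are the Fujimoto–Belleau annulation of enol lactones with carbanions, the magnesium methoxide methanolysis of 4‑methoxy‑2‑pyranones at the lactone carbonyl, and the Claisen‑mode cyclisation of 3,5,7‑triketo esters and 6‑(2‑oxoalkyl)‑2‑pyranones to acylphloroglucinols. Each ring closes in a 6‑(enolexo)‑exo‑trig mode, for which the E enol ether inherited from the pyranone holds C1 and C4 on the same side of the C5=C6 bond. No stereocentre is formed, the two methine centres of 9 (a diastereomer mixture) becoming aromatic carbons. The step needs 1,2‑addition instead of proton abstraction from the 6‑propyl group or 1,6‑addition, which the hard lithium enolate at −78 °C and the enol‑ester carbonyl should favour, and it needs the second enolate to survive, which is why the two acylations are run one after the other (the acidic β‑keto ester C–H of 8 would quench a bis‑enolate). Claisen closure is the only productive mode, since O‑acylation would need an eight‑membered ring and aldol attack of C3 on the butanoyl ketone gives a quaternary centre that cannot aromatise and reverts, while the methoxy group never has to be told apart from a hydroxyl.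

Compound list
1 | ethyl 2‑methyl‑3‑oxobutanoate (racemic) | CCOC(=O)C(C)C(C)=O | starting material
2 | N‑methoxy‑N‑methylbutanamide | CCCC(=O)N(C)OC | starting material
3 | ethyl 2‑methyl‑3,5‑dioxooctanoate (racemic, largely enolised) | CCCC(=O)CC(=O)C(C)C(=O)OCC | intermediate
4 | 4‑hydroxy‑3‑methyl‑6‑propyl‑2H‑pyran‑2‑one | CCCC1=CC(O)=C(C)C(=O)O1 | intermediate
5 | dimethyl sulfate | COS(=O)(=O)OC | starting material
6 | 4‑methoxy‑3‑methyl‑6‑propyl‑2H‑pyran‑2‑one | CCCC1=CC(OC)=C(C)C(=O)O1 | intermediate
7 | dimethyl pentanedioate (dimethyl glutarate) | COC(=O)CCCC(=O)OC | starting material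
8 | dimethyl 2‑[(2E)‑3‑methoxy‑2‑methyl‑5‑oxooct‑2‑enoyl]pentanedioate (racemic, present as its lithium enolate) | CCCC(=O)C/C(OC)=C(/C)C(=O)C(C(=O)OC)CCC(=O)OC | intermediate
9 | dimethyl 2,4‑bis[(2E)‑3‑methoxy‑2‑methyl‑5‑oxooct‑2‑enoyl]pentanedioate (diastereomer mixture, present as enolates) | CCCC(=O)C/C(OC)=C(/C)C(=O)C(C(=O)OC)CC(C(=O)OC)C(=O)/C(C)=C(\CC(=O)CCC)OC | intermediate
10 | pseudoaspidin, bis(3‑butanoyl‑2,6‑dihydroxy‑4‑methoxy‑5‑methylphenyl)methane | CCCC(=O)c1c(O)c(Cc2c(O)c(C)c(OC)c(C(=O)CCC)c2O)c(O)c(C)c1OC | target

Total step count: 4. Longest linear sequence: 4 (steps 1–4; dimethyl glutarate enters at step 4).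

Steps most likely to fail

Step 4. The ester enolate may abstract a proton from the 6‑propyl group of 6 or add at C6 instead of transferring the acyl group. The third equivalent of base may also remove a γ‑proton of the first arm instead of the ester α‑proton, or ring closure may stall at the polyanion stage. The fallback sets out from 6 and comes back at 9, using known reaction types only. Hydrogenation of the 5,6‑double bond of 6 (H2, palladium on carbon, EtOAc) would give the δ‑lactone 4‑methoxy‑3‑methyl‑6‑propyl‑5,6‑dihydro‑2H‑pyran‑2‑one F1, which has no enol‑ester leaving group. The bis‑lithium enolate of 7 (LiN(i‑Pr)2, 2.2 equiv, THF, −78 °C) would add to two molecules of F1 in the ordinary ester‑enolate/δ‑lactone Claisen reaction, whose lactolate adducts persist at low temperature and set free no acidic C–H. This would give dimethyl 2,4‑bis[(2E)‑5‑hydroxy‑3‑methoxy‑2‑methyloct‑2‑enoyl]pentanedioate F2 (in equilibrium with its lactol forms). Oxidation of both secondary alcohols with Dess–Martin periodinane would then return to 9, which would be closed to 10 with Mg(OMe)2 in methanol as in step 4.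

Step 3. Alkylation may occur at the lactone carbonyl oxygen (giving the isomeric 4‑pyranone ether) or at C3. The fallback sets out from 1 and comes back at 6, fixing the enol ether before the lactone exists. Compound 1 would be treated with trimethyl orthoformate and catalytic H2SO4 to give ethyl (2E)‑3‑methoxy‑2‑methylbut‑2‑enoate F3 (partial ester exchange would not matter). γ‑Deprotonation (LiN(i‑Pr)2, THF, −78 °C) and acylation of the dienolate with 2 would give ethyl (2E)‑3‑methoxy‑2‑methyl‑5‑oxooct‑2‑enoate F4, which would lactonise with loss of ethanol (DBU, toluene, heat) to 6.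

Step 1. Proton transfer from the product or from the amide α‑position may quench the dianion, or acylation may occur on oxygen. The fallback sets out from 1 and comes back at 3 under neutral conditions. Compound 1 would be silylated twice (Me3SiCl/Et3N, then LiN(i‑Pr)2/Me3SiCl) to 1‑ethoxy‑2‑methyl‑1,3‑bis(trimethylsilyloxy)buta‑1,3‑diene F5. Its terminal carbon would be acylated with butanoyl chloride (CH2Cl2, −78 → 20 °C) in a Mukaiyama‑type reaction, giving 3 after aqueous work‑up.

Further compounds
F1 | step 4 | 4‑methoxy‑3‑methyl‑6‑propyl‑5,6‑dihydro‑2H‑pyran‑2‑one (racemic) | CCCC1CC(OC)=C(C)C(=O)O1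
F2 | step 4 | dimethyl 2,4‑bis[(2E)‑5‑hydroxy‑3‑methoxy‑2‑methyloct‑2‑enoyl]pentanedioate (stereoisomer mixture) | CCCC(O)C/C(OC)=C(/C)C(=O)C(C(=O)OC)CC(C(=O)OC)C(=O)/C(C)=C(\CC(O)CCC)OC
F3 | step 3 | ethyl (2E)‑3‑methoxy‑2‑methylbut‑2‑enoate | CCOC(=O)/C(C)=C(\C)OC
F4 | step 3 | ethyl (2E)‑3‑methoxy‑2‑methyl‑5‑oxooct‑2‑enoate | CCCC(=O)C/C(OC)=C(/C)C(=O)OCC
F5 | step 1 | 1‑ethoxy‑2‑methyl‑1,3‑bis(trimethylsilyloxy)buta‑1,3‑diene (E/Z mixture) | CCOC(O[Si](C)(C)C)=C(C)C(=C)O[Si](C)(C)C
A1 | direct plan | 2‑methylbenzene‑1,3,5‑triol (2‑methylphloroglucinol) | Cc1c(O)cc(O)cc1O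
A2 | direct plan | 1‑(2,4,6‑trihydroxy‑3‑methylphenyl)butan‑1‑one | CCCC(=O)c1c(O)cc(O)c(C)c1O
A3 | direct plan | 1‑(4,6‑dihydroxy‑2‑methoxy‑3‑methylphenyl)butan‑1‑one | CCCC(=O)c1c(OC)c(C)c(O)cc1O
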